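**Retrosynthetic overview**
1. Feature: in the trans-fused 6,12-lactone (ring O–C6–C7–C11–C12) the C8 oxygen is homoallylic to the exocyclic C11=C13 alkene through C7. This O–C8–C7–C11=C13 array is the retron of a γ-attack, at C7, of a 3-(stannylmethyl)butenolide (C13–C11=C7) on a C8 aldehyde.
2. Key disconnection C7–C8 opens the ten-membered carbocycle (C1–C10) to the stannane aldehyde 26, which already holds the lactone, the C6 centre and both ring-cis trisubstituted alkenes. After closure only O8 acylation and C14/C15 adjustment remain (PMB on O15, TBDPS on O14).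
3. Butenolide 24 comes from ring-closing metathesis of the 2-(tributylstannylmethyl)acrylate 23 of the C6 carbinol 19. Tin is put in by radical SH2' exchange on the allyl sulfone ester 22.
4. C6 is set by zinc–ProPhenol alkynylation of enal 15, followed by semihydrogenation. The chain comes from two Horner–Wadsworth–Emmons reactions of alkylated triethyl phosphonoacetates (C4=C5 first, then C1=C10).
5. Ring order: five-membered lactone (step 18), then ten-membered carbocycle (step 21).

Key step: step 21

Remark on numbering: germacrane numbering is used throughout (C1–C10 ring carbons; C12 lactone carbonyl, C13 exocyclic methylene; C14 on C10; C15 on C4).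
Assumption: the (S,S)-ProPhenol ligand is taken as the enantiomer that directs the alkynyl group to the Si face of the C6 aldehyde; if the sense is the opposite, the (R,R)-ligand is used with nothing else changed.

Step 1
Reactants: 1 triethyl phosphonoacetate; 2 (3-bromopropoxy)(tert-butyl)dimethylsilane
Product: 3 ethyl 5-[(tert-butyldimethylsilyl)oxy]-2-(diethoxyphosphoryl)pentanoate (racemic)
Conditions: NaH, DMF, 0 °C; then 2, NaI (cat.), 60 °C (1 in excess)
Reagents that add atoms: none
Why: SN2 C-alkylation of the sodium phosphonoacetate carbanion by a primary bromide (iodide-catalysed), with 1 in excess to hold back dialkylation; the silyl ether is inert to this soft nucleophile.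

Step 2
Reactants: 3; 4 2,2-dimethoxyacetaldehyde (dried organic solution made from the commercial aqueous one)
Product: 5 ethyl (2E)-2-{3-[(tert-butyldimethylsilyl)oxy]propyl}-4,4-dimethoxybut-2-enoate
Conditions: NaH, THF, 0 °C → rt
Reagents that add atoms: none
Why: Horner–Wadsworth–Emmons olefination of a non-enolisable aldehyde, in which reversible addition lets the ester and the acetal carbon settle trans, giving the C4=C5 alkene with C15 trans to C6 (C3 cis to C6); any minor geometric isomer would be removed by chromatography.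

Step 3
Reactants: 5
Product: 6 (2E)-2-{3-[(tert-butyldimethylsilyl)oxy]propyl}-4,4-dimethoxybut-2-en-1-ol
Conditions: iBu2AlH (2.2 equiv), CH2Cl2, −78 °C; aq. potassium sodium tartrate
Reagents that add atoms: none
Why: Ester reduction by iBu2AlH at low temperature takes the conjugated ester to the allylic alcohol by 1,2-hydride delivery and leaves the acetal, the silyl ether and the alkene geometry untouched.

Step 4
Reactants: 6
Product: 7 tert-butyl{[(4E)-6,6-dimethoxy-4-{[(4-methoxybenzyl)oxy]methyl}hex-4-en-1-yl]oxy}dimethylsilane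
Conditions: NaH, 4-methoxybenzyl chloride, Bu4NI (cat.), THF/DMF, 0 °C → rt
Reagents that add atoms: 4-methoxybenzyl chloride, COc1ccc(CCl)cc1
Why: Williamson etherification of the primary allylic alkoxide with a benzylic chloride; the acetal and the silyl ether are stable to NaH.

Step 5
Reactants: 7
Product: 8 (4E)-6,6-dimethoxy-4-{[(4-methoxybenzyl)oxy]methyl}hex-4-en-1-ol
Conditions: Bu4NF, THF, 0 °C → rt
Reagents that add atoms: none
Why: Fluoride-mediated desilylation, driven by the strong Si–F bond, frees only the C1 hydroxyl since the PMB ether and the acetal do not react with Bu4NF.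

Step 6
Reactants: 8
Product: 9 (4E)-6,6-dimethoxy-4-{[(4-methoxybenzyl)oxy]methyl}hex-4-enal
Conditions: Dess–Martin periodinane, NaHCO3, CH2Cl2, 0 °C → rt
Reagents that add atoms: none
Why: Dess–Martin oxidation converts the primary alcohol to the aldehyde under buffered, water-free conditions, so the acid-labile unsaturated acetal survives and no over-oxidation occurs.

Step 7
Reactants: 1 triethyl phosphonoacetate; 10 (2-bromoethoxy)(tert-butyl)dimethylsilane
Product: 11 ethyl 4-[(tert-butyldimethylsilyl)oxy]-2-(diethoxyphosphoryl)butanoate (racemic)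
Conditions: NaH, DMF, 0 °C; then 10, NaI (cat.), 70 °C (1 in excess)
Reagents that add atoms: none
Why: SN2 C-alkylation of the phosphonoacetate carbanion as in step 1; iodide catalysis and gentle heating make up for the slower displacement next to the silyloxy group.

Step 8
Reactants: 9; 11
Product: 12 ethyl (2E,6E)-2-{2-[(tert-butyldimethylsilyl)oxy]ethyl}-8,8-dimethoxy-6-{[(4-methoxybenzyl)oxy]methyl}octa-2,6-dienoate
Conditions: NaH, THF, 0 °C → rt (anion of 11 preformed)
Reagents that add atoms: none
Why: Horner–Wadsworth–Emmons olefination of the aliphatic aldehyde with the preformed phosphonate anion, which gives the trisubstituted enoate with the ester (C14) trans to C2 under thermodynamic control; the minor isomer would be separated.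

Step 9
Reactants: 12
Product: 13 (2E,6E)-2-{2-[(tert-butyldimethylsilyl)oxy]ethyl}-8,8-dimethoxy-6-{[(4-methoxybenzyl)oxy]methyl}octa-2,6-dien-1-ol
Conditions: iBu2AlH (2.2 equiv), CH2Cl2, −78 °C; aq. potassium sodium tartrate
Reagents that add atoms: none
Why: Ester reduction by iBu2AlH gives the C14 allylic alcohol; acetal, PMB and silyl ethers are inert.

Step 10
Reactants: 13
Product: 14 tert-butyldiphenylsilyl ether of 13 at O14, that is (2E,6E)-1-[(tert-butyldiphenylsilyl)oxy]-2-{2-[(tert-butyldimethylsilyl)oxy]ethyl}-8,8-dimethoxy-6-{[(4-methoxybenzyl)oxy]methyl}octa-2,6-diene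
Conditions: tert-butyldiphenylsilyl chloride, imidazole, DMF, rt
Reagents that add atoms: tert-butyldiphenylsilyl chloride, CC(C)(C)[Si](Cl)(c1ccccc1)c1ccccc1
Why: Silylation of the primary allylic alcohol with imidazole as base and nucleophilic catalyst puts a robust silyl group on O14 that outlasts the later removal of the O8 TBS group.

Step 11
Reactants: 14
Product: 15 (2E,6E)-9-[(tert-butyldimethylsilyl)oxy]-7-{[(tert-butyldiphenylsilyl)oxy]methyl}-3-{[(4-methoxybenzyl)oxy]methyl}nona-2,6-dienal (CHO cis to the C3 chain, trans to CH2OPMB)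
Conditions: PPTS (cat.), acetone/H2O (10:1), rt
Reagents that add atoms: water, O
Why: Acid-catalysed acetal hydrolysis; the α,β-unsaturated dimethyl acetal ionises through an allylic oxocarbenium ion so easily that catalytic PPTS at room temperature suffices, conditions that neither cleave the silyl or PMB ethers nor scramble the alkene geometry.

Step 12
Reactants: 15; 16 ethynyltrimethylsilane
Product: 17 (3R,4E,8E)-11-[(tert-butyldimethylsilyl)oxy]-9-{[(tert-butyldiphenylsilyl)oxy]methyl}-5-{[(4-methoxybenzyl)oxy]methyl}-1-(trimethylsilyl)undeca-4,8-dien-1-yn-3-ol (6R in germacrane numbering)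
Conditions: (S,S)-ProPhenol (20 mol%), Ph3P=O (40 mol%), Me2Zn (3 equiv), 16 (3 equiv), toluene, 0 °C
Reagents that add atoms: none
Why: Catalytic enantioselective alkynylzinc addition (zinc–ProPhenol alkynylation), in which the dinuclear zinc complex of the chiral ligand holds the aldehyde and the zinc acetylide together and delivers the alkynyl group to the Si face of C6, which sets 6R; enals are good substrates for this addition.

Step 13
Reactants: 17
Product: 18 (3R,4E,8E)-11-[(tert-butyldimethylsilyl)oxy]-9-{[(tert-butyldiphenylsilyl)oxy]methyl}-5-{[(4-methoxybenzyl)oxy]methyl}undeca-4,8-dien-1-yn-3-ol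
Conditions: K2CO3 (cat.), MeOH, 0 °C → rt
Reagents that add atoms: none
Why: Methanolysis of the alkynyl C–Si bond under mild carbonate catalysis removes only the alkynyl TMS group; the alkyl silyl ethers are far slower to react.

Step 14
Reactants: 18
Product: 19 (3S,4E,8E)-11-[(tert-butyldimethylsilyl)oxy]-9-{[(tert-butyldiphenylsilyl)oxy]methyl}-5-{[(4-methoxybenzyl)oxy]methyl}undeca-1,4,8-trien-3-ol
Conditions: H2 (1 atm), Pd/CaCO3 poisoned with Pb(OAc)2 (Lindlar catalyst), quinoline, EtOAc, rt
Reagents that add atoms: none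
Why: Lindlar semihydrogenation stops at the alkene because the poisoned palladium surface binds the alkyne much more strongly than alkenes, and the trisubstituted alkenes and the benzyl-type ether are not touched; the C6 centre is unaffected (its descriptor changes from R to S only because the CIP priorities change).

Step 15
Reactants: 20 2-(bromomethyl)acrylic acid
Product: 21 2-[(phenylsulfonyl)methyl]acrylic acid
Conditions: PhSO2Na (1.2 equiv), MeOH, reflux; then aq. HCl
Reagents that add atoms: sodium benzenesulfinate, [Na+].[O-]S(=O)c1ccccc1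
Why: Nucleophilic displacement of the allylic bromide by the soft sulfinate S-nucleophile (direct and allylic attack give the same product on this symmetric allyl system) gives the allyl sulfone acid.

Step 16
Reactants: 19; 21
Product: 22 (3S,4E,8E)-11-[(tert-butyldimethylsilyl)oxy]-9-{[(tert-butyldiphenylsilyl)oxy]methyl}-5-{[(4-methoxybenzyl)oxy]methyl}undeca-1,4,8-trien-3-yl 2-[(phenylsulfonyl)methyl]acrylate
Conditions: N,N'-diisopropylcarbodiimide, DMAP (0.1 equiv), CH2Cl2, 0 °C → rt
Reagents that add atoms: none
Why: Carbodiimide/DMAP (Steglich) esterification acylates the secondary carbinol under neutral conditions that do not ionise the doubly allylic C6–O bond, so the configuration at C6 is retained.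

Step 17
Reactants: 22
Product: 23 (3S,4E,8E)-11-[(tert-butyldimethylsilyl)oxy]-9-{[(tert-butyldiphenylsilyl)oxy]methyl}-5-{[(4-methoxybenzyl)oxy]methyl}undeca-1,4,8-trien-3-yl 2-[(tributylstannyl)methyl]acrylate
Conditions: Bu3SnH (2.2 equiv), AIBN (cat.), benzene, 80 °C
Reagents that add atoms: tributyltin hydride, CCCC[SnH](CCCC)CCCC
Why: Radical SH2' stannylation of an allyl sulfone, in which Bu3Sn• adds to the terminal acrylate carbon, the α-ester radical expels PhSO2• by β-scission and a second equivalent of Bu3SnH carries the chain; because the allyl unit is symmetric the regiochemistry is not in question.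

Step 18
Reactants: 23
Product: 24 (5R)-5-[(1E,5E)-8-[(tert-butyldimethylsilyl)oxy]-6-{[(tert-butyldiphenylsilyl)oxy]methyl}-2-{[(4-methoxybenzyl)oxy]methyl}octa-1,5-dien-1-yl]-3-[(tributylstannyl)methyl]furan-2(5H)-one
Conditions: second-generation Grubbs catalyst (10 mol%), CH2Cl2 (0.005 M), 40 °C
Reagents that add atoms: none
Why: Ring-closing metathesis, in which the ruthenium carbene forms at the monosubstituted vinyl group and closes onto the acrylate alkene to give the five-membered butenolide with loss of ethylene, this closure being faster than any reaction with the hindered trisubstituted alkenes; the C13–Sn bond is a spectator.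

Step 19
Reactants: 24
Product: 25 (5R)-5-[(1E,5E)-6-{[(tert-butyldiphenylsilyl)oxy]methyl}-8-hydroxy-2-{[(4-methoxybenzyl)oxy]methyl}octa-1,5-dien-1-yl]-3-[(tributylstannyl)methyl]furan-2(5H)-one
Conditions: PPTS (0.2 equiv), MeOH/CH2Cl2, rt
Reagents that add atoms: none
Why: Acid-catalysed methanolysis of silyl ethers is much faster for the primary TBS group than for the bulkier TBDPS group, so only O8 is freed; the ester-deactivated allylstannane and the PMB ether tolerate PPTS.

Step 20
Reactants: 25
Product: 26 (3E,7E)-3-{[(tert-butyldiphenylsilyl)oxy]methyl}-7-{[(4-methoxybenzyl)oxy]methyl}-8-{(2R)-5-oxo-4-[(tributylstannyl)methyl]-2,5-dihydrofuran-2-yl}octa-3,7-dienal (C8 aldehyde, used at once)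
Conditions: Dess–Martin periodinane, NaHCO3, CH2Cl2, 0 °C
Reagents that add atoms: none
Why: Dess–Martin oxidation under bicarbonate buffer gives the β,γ-unsaturated aldehyde without acid or base strong enough to move the C1=C10 alkene into conjugation or to touch the C–Sn bond.

Step 21
Reactants: 26
Product: 27 (6R,7R,8R)-14-[(tert-butyldiphenylsilyl)oxy]-8-hydroxy-15-[(4-methoxybenzyl)oxy]germacra-1(10),4,11(13)-trien-12,6-olide (ten-membered ring with both alkenes cis in the ring, trans-fused α-methylene lactone, free C8 hydroxyl)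
Conditions: BF3·OEt2 (3 equiv), CH2Cl2, −78 °C, slow addition of 26 (final 0.002 M); aq. NaHCO3
Reagents that add atoms: none
Why: Proposed new method: BF3 coordinates the C8 aldehyde and C7, the γ-carbon of the allylstannane unit C13–C11=C7, attacks it in an open SE2' transition state, the C13–Sn bond stabilising the positive charge that develops at C11 before tin leaves as Bu3SnF and the alkene appears at C11=C13; the closest known reactions are the BF3-promoted additions of 2-(tributylstannylmethyl)acrylates to aldehydes and the BF3-promoted macrocyclisations of allylstannane aldehydes to ten- to fourteen-membered rings, neither of which has been run with the stannane held in a butenolide. The ten-membered carbocycle closes by 10-exo-trig attack on the C8 carbonyl, the oxygen staying outside the ring, and the five-membered lactone is carried through unchanged. C7 is controlled by the C6 centre: attack anti to the C5 substituent is the staggered trajectory and gives the trans-fused lactone (H6 and H7 anti). C8 is controlled by the open transition state, which in Lewis-acid additions of γ-substituted allylstannanes gives the syn adduct, here C6 and O8 syn along C11–C7–C8–C9, that is attack on the Si face of the aldehyde. The step needs cyclisation to beat oligomerisation, protodestannylation and conjugation of the β,γ-unsaturated aldehyde; high dilution, −78 °C and the two ring-cis trisubstituted alkenes, which fold C8 towards C7, are what should secure it.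

Step 22
Reactants: 27; 28 (S)-2-methylbutanoic acid
Product: 29 (6R,7R,8R)-14-[(tert-butyldiphenylsilyl)oxy]-15-[(4-methoxybenzyl)oxy]-8-{[(2S)-2-methylbutanoyl]oxy}germacra-1(10),4,11(13)-trien-12,6-olide
Conditions: N,N'-diisopropylcarbodiimide, DMAP (0.2 equiv), CH2Cl2, 0 °C → rt
Reagents that add atoms: none
Why: Steglich esterification of the secondary C8 alcohol; catalytic DMAP at low temperature keeps epimerisation of the α-stereocentre of 28 low, and the α-methylene lactone only adds DMAP reversibly.

Step 23
Reactants: 29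
Product: 30 (6R,7R,8R)-14-hydroxy-15-[(4-methoxybenzyl)oxy]-8-{[(2S)-2-methylbutanoyl]oxy}germacra-1(10),4,11(13)-trien-12,6-olide
Conditions: HF·pyridine, pyridine, THF, 0 °C → rt
Reagents that add atoms: none
Why: Buffered fluoride desilylation cleaves the primary TBDPS ether without basic conditions that would add to the α-methylene lactone or cleave the esters.

Step 24
Reactants: 30
Product: 31 (6R,7R,8R)-15-[(4-methoxybenzyl)oxy]-8-{[(2S)-2-methylbutanoyl]oxy}-14-oxogermacra-1(10),4,11(13)-trien-12,6-olide
Conditions: MnO2 (activated, excess), CH2Cl2, rt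
Reagents that add atoms: none
Why: MnO2 oxidises allylic alcohols selectively under neutral conditions, giving the C14 enal without change of the C1=C10 geometry; O15 is still protected, so no choice between two allylic alcohols arises.

Step 25
Reactants: 31
Product: 32 target, (6R,7R,8R)-15-hydroxy-8-{[(2S)-2-methylbutanoyl]oxy}-14-oxogermacra-1(10),4,11(13)-trien-12,6-olide (CNP0168859.6)
Conditions: DDQ (1.3 equiv), CH2Cl2/pH 7 phosphate buffer (10:1), 0 °C
Reagents that add atoms: none
Why: Oxidative cleavage of the PMB ether by DDQ (hydride abstraction from the electron-rich benzylic position, then hydrolysis) frees the C15 alcohol; at 0 °C with a slight excess the liberated allylic alcohol should not be oxidised further.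

**Compound list**
1 | triethyl phosphonoacetate | CCOC(=O)CP(=O)(OCC)OCC | starting material
2 | (3-bromopropoxy)(tert-butyl)dimethylsilane | BrCCCO[Si](C)(C)C(C)(C)C | starting material
3 | ethyl 5-[(tert-butyldimethylsilyl)oxy]-2-(diethoxyphosphoryl)pentanoate | CCOC(=O)C(CCCO[Si](C)(C)C(C)(C)C)P(=O)(OCC)OCC | intermediate
4 | 2,2-dimethoxyacetaldehyde | COC(OC)C=O | starting material
5 | ethyl (2E)-2-{3-[(tert-butyldimethylsilyl)oxy]propyl}-4,4-dimethoxybut-2-enoate | CCOC(=O)/C(CCCO[Si](C)(C)C(C)(C)C)=C/C(OC)OC | intermediate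
6 | (2E)-2-{3-[(tert-butyldimethylsilyl)oxy]propyl}-4,4-dimethoxybut-2-en-1-ol | OC/C(CCCO[Si](C)(C)C(C)(C)C)=C/C(OC)OC | intermediate
7 | PMB ether of 6 | COc1ccc(COC/C(CCCO[Si](C)(C)C(C)(C)C)=C/C(OC)OC)cc1 | intermediate
8 | (4E)-6,6-dimethoxy-4-{[(4-methoxybenzyl)oxy]methyl}hex-4-en-1-ol | COc1ccc(COC/C(CCCO)=C/C(OC)OC)cc1 | intermediate
9 | (4E)-6,6-dimethoxy-4-{[(4-methoxybenzyl)oxy]methyl}hex-4-enal | COc1ccc(COC/C(CCC=O)=C/C(OC)OC)cc1 | intermediate
10 | (2-bromoethoxy)(tert-butyl)dimethylsilane | BrCCO[Si](C)(C)C(C)(C)C | starting material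
11 | ethyl 4-[(tert-butyldimethylsilyl)oxy]-2-(diethoxyphosphoryl)butanoate | CCOC(=O)C(CCO[Si](C)(C)C(C)(C)C)P(=O)(OCC)OCC | intermediate
12 | ethyl (2E,6E)-2-{2-[(tert-butyldimethylsilyl)oxy]ethyl}-8,8-dimethoxy-6-{[(4-methoxybenzyl)oxy]methyl}octa-2,6-dienoate | CCOC(=O)/C(CCO[Si](C)(C)C(C)(C)C)=C/CC/C(COCc1ccc(OC)cc1)=C\C(OC)OC | intermediate
13 | (2E,6E)-2-{2-[(tert-butyldimethylsilyl)oxy]ethyl}-8,8-dimethoxy-6-{[(4-methoxybenzyl)oxy]methyl}octa-2,6-dien-1-ol | OC/C(CCO[Si](C)(C)C(C)(C)C)=C/CC/C(COCc1ccc(OC)cc1)=C\C(OC)OC | intermediate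
14 | O14-tert-butyldiphenylsilyl ether of 13 | CC(C)(C)[Si](OC/C(CCO[Si](C)(C)C(C)(C)C)=C/CC/C(COCc1ccc(OC)cc1)=C\C(OC)OC)(c1ccccc1)c1ccccc1 | intermediate
15 | (2E,6E)-9-[(tert-butyldimethylsilyl)oxy]-7-{[(tert-butyldiphenylsilyl)oxy]methyl}-3-{[(4-methoxybenzyl)oxy]methyl}nona-2,6-dienal | O=C/C=C(/COCc1ccc(OC)cc1)CC/C=C(/CO[Si](c1ccccc1)(c1ccccc1)C(C)(C)C)CCO[Si](C)(C)C(C)(C)C | intermediate
16 | ethynyltrimethylsilane | C#C[Si](C)(C)C | starting material
17 | (3R,4E,8E)-TMS-propargylic alcohol | O[C@@H](C#C[Si](C)(C)C)/C=C(/COCc1ccc(OC)cc1)CC/C=C(/CO[Si](c1ccccc1)(c1ccccc1)C(C)(C)C)CCO[Si](C)(C)C(C)(C)C | intermediate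
18 | (3R,4E,8E)-terminal propargylic alcohol | O[C@@H](C#C)/C=C(/COCc1ccc(OC)cc1)CC/C=C(/CO[Si](c1ccccc1)(c1ccccc1)C(C)(C)C)CCO[Si](C)(C)C(C)(C)C | intermediate
19 | (3S,4E,8E)-undeca-1,4,8-trien-3-ol (C6 vinyl carbinol) | O[C@@H](C=C)/C=C(/COCc1ccc(OC)cc1)CC/C=C(/CO[Si](c1ccccc1)(c1ccccc1)C(C)(C)C)CCO[Si](C)(C)C(C)(C)C | intermediate
20 | 2-(bromomethyl)acrylic acid | C=C(CBr)C(=O)O | starting material
21 | 2-[(phenylsulfonyl)methyl]acrylic acid | C=C(CS(=O)(=O)c1ccccc1)C(=O)O | intermediate
22 | 2-[(phenylsulfonyl)methyl]acrylate of 19 | C=C(CS(=O)(=O)c1ccccc1)C(=O)O[C@@H](C=C)/C=C(/COCc1ccc(OC)cc1)CC/C=C(/CO[Si](c1ccccc1)(c1ccccc1)C(C)(C)C)CCO[Si](C)(C)C(C)(C)C | intermediate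
23 | 2-[(tributylstannyl)methyl]acrylate of 19 | C=C(C[Sn](CCCC)(CCCC)CCCC)C(=O)O[C@@H](C=C)/C=C(/COCc1ccc(OC)cc1)CC/C=C(/CO[Si](c1ccccc1)(c1ccccc1)C(C)(C)C)CCO[Si](C)(C)C(C)(C)C | intermediate
24 | (5R)-3-[(tributylstannyl)methyl]butenolide, O8-TBS | O=C1O[C@H](/C=C(/COCc2ccc(OC)cc2)CC/C=C(/CO[Si](c2ccccc2)(c2ccccc2)C(C)(C)C)CCO[Si](C)(C)C(C)(C)C)C=C1C[Sn](CCCC)(CCCC)CCCC | intermediate
25 | (5R)-3-[(tributylstannyl)methyl]butenolide, free C8 alcohol | O=C1O[C@H](/C=C(/COCc2ccc(OC)cc2)CC/C=C(/CO[Si](c2ccccc2)(c2ccccc2)C(C)(C)C)CCO)C=C1C[Sn](CCCC)(CCCC)CCCC | intermediate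
26 | (5R)-3-[(tributylstannyl)methyl]butenolide C8 aldehyde (key-step precursor) | O=C1O[C@H](/C=C(/COCc2ccc(OC)cc2)CC/C=C(/CO[Si](c2ccccc2)(c2ccccc2)C(C)(C)C)CC=O)C=C1C[Sn](CCCC)(CCCC)CCCC | intermediate
27 | (6R,7R,8R)-8-hydroxy germacranolide, O14-TBDPS, O15-PMB (key-step product) | O=C1O[C@@H]2/C=C(/COCc3ccc(OC)cc3)CC/C=C(/CO[Si](c3ccccc3)(c3ccccc3)C(C)(C)C)C[C@@H](O)[C@H]2C1=C | intermediate
28 | (S)-2-methylbutanoic acid | CC[C@H](C)C(=O)O | starting material
29 | 8-O-[(2S)-2-methylbutanoyl] ester of 27 | O=C1O[C@@H]2/C=C(/COCc3ccc(OC)cc3)CC/C=C(/CO[Si](c3ccccc3)(c3ccccc3)C(C)(C)C)C[C@@H](OC(=O)[C@@H](C)CC)[C@H]2C1=C | intermediate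
30 | 14-hydroxy 15-O-PMB ester | O=C1O[C@@H]2/C=C(/COCc3ccc(OC)cc3)CC/C=C(/CO)C[C@@H](OC(=O)[C@@H](C)CC)[C@H]2C1=C | intermediate
31 | 14-oxo 15-O-PMB ester | O=C1O[C@@H]2/C=C(/COCc3ccc(OC)cc3)CC/C=C(/C=O)C[C@@H](OC(=O)[C@@H](C)CC)[C@H]2C1=C | intermediate
32 | CNP0168859.6 | C=C1C(=O)O[C@@H]2/C=C(/CO)CC/C=C(/C=O)C[C@@H](OC(=O)[C@@H](C)CC)[C@@H]12 | target

Total step count: 25. Longest linear sequence: 23 steps (steps 1–6, 8–14 and 16–25; steps 7 and 15 make the side reagents 11 and 21).

**Steps most likely to fail**

1. Step 21 (key macrocyclisation). The ester-deactivated allylstannane may attack the BF3-bound aldehyde too slowly, so that protodestannylation, migration of the C1=C10 alkene into conjugation with the aldehyde or intermolecular coupling take over; the aldehyde face may also be chosen wrongly. The fallback uses known chemistry and sets out from 26. Iododestannylation with I2 (CH2Cl2, −78 → 0 °C) gives the allylic iodide (3E,7E)-3-{[(tert-butyldiphenylsilyl)oxy]methyl}-8-[(2R)-4-(iodomethyl)-5-oxo-2,5-dihydrofuran-2-yl]-7-{[(4-methoxybenzyl)oxy]methyl}octa-3,7-dienal F1; its allylic isomer, should it form first, leads to the same allylchromium species. CrCl2 (divalent chromium) in THF at high dilution then closes the same C7–C8 bond by Nozaki–Hiyama allylation through a closed chair transition state. Because C6 is trans to the metal-bearing CH2 on the allyl unit, this chair is expected to give the anti adduct, the (6R,7R,8S)-8-epimer of 27 F2. Mitsunobu esterification of F2 with 28 (PPh3, DIAD, THF) inverts C8 and comes back to the route at 29.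

2. Step 18 (ring-closing metathesis with tin present). Closure onto the hindered, electron-poor 1,1-disubstituted alkene may be slow, a seven-membered closure onto C1=C10 may compete, or the allyl–tin group may be lost at ruthenium. The fallback sets out from 19 and brings tin in after the ring is closed. Steglich esterification of 19 with 20 (N,N'-diisopropylcarbodiimide, catalytic DMAP, 0 °C) gives the 2-(bromomethyl)acrylate of 19 F3. Ring-closing metathesis of this tin-free, less hindered ester with second-generation Grubbs catalyst gives the (5R)-3-(bromomethyl)butenolide with O8-TBS F4. Stannylation of the allylic bromide with (Bu3Sn)2 and catalytic Pd2(dba)3 (zerovalent palladium, THF, rt), which goes through a π-allyl complex and delivers tin to the less hindered terminus C13, comes back at 24.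

3. Step 12 (alkynylation at C6). Facial selectivity may be poor on this β,β-disubstituted enal, or the enal may lose its geometry under the basic zinc alkoxide conditions. The fallback sets out from 15 and sets C6 by reduction. Addition of LiC≡CSiMe3 (from 16 and n-BuLi, THF, −78 °C) gives the racemic TMS-propargylic alcohol F5. Dess–Martin oxidation gives the alkenyl alkynyl ketone F6. Corey–Bakshi–Shibata reduction (2-methyl-CBS-oxazaborolidine, catecholborane, −78 °C, with the catalyst enantiomer that gives 6R) comes back at 17.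

**Further compounds**
F1 | step 21 | (3E,7E)-3-{[(tert-butyldiphenylsilyl)oxy]methyl}-8-[(2R)-4-(iodomethyl)-5-oxo-2,5-dihydrofuran-2-yl]-7-{[(4-methoxybenzyl)oxy]methyl}octa-3,7-dienal | O=C1O[C@H](/C=C(/COCc2ccc(OC)cc2)CC/C=C(/CO[Si](c2ccccc2)(c2ccccc2)C(C)(C)C)CC=O)C=C1CI
F2 | step 21 | (6R,7R,8S)-8-epimer of 27 | O=C1O[C@@H]2/C=C(/COCc3ccc(OC)cc3)CC/C=C(/CO[Si](c3ccccc3)(c3ccccc3)C(C)(C)C)C[C@H](O)[C@H]2C1=C
F3 | step 18 | 2-(bromomethyl)acrylate of 19 | C=C(CBr)C(=O)O[C@@H](C=C)/C=C(/COCc1ccc(OC)cc1)CC/C=C(/CO[Si](c1ccccc1)(c1ccccc1)C(C)(C)C)CCO[Si](C)(C)C(C)(C)C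
F4 | step 18 | (5R)-3-(bromomethyl)butenolide, O8-TBS | O=C1O[C@H](/C=C(/COCc2ccc(OC)cc2)CC/C=C(/CO[Si](c2ccccc2)(c2ccccc2)C(C)(C)C)CCO[Si](C)(C)C(C)(C)C)C=C1CBr
F5 | step 12 | racemic TMS-propargylic alcohol (racemate of 17) | OC(C#C[Si](C)(C)C)/C=C(/COCc1ccc(OC)cc1)CC/C=C(/CO[Si](c1ccccc1)(c1ccccc1)C(C)(C)C)CCO[Si](C)(C)C(C)(C)C
F6 | step 12 | alkenyl alkynyl ketone (C6 ketone) | O=C(C#C[Si](C)(C)C)/C=C(/COCc1ccc(OC)cc1)CC/C=C(/CO[Si](c1ccccc1)(c1ccccc1)C(C)(C)C)CCO[Si](C)(C)C(C)(C)C
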